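**Numbering used throughout:** 1 2,4,6-trihydroxybenzaldehyde; 2 prenol; 3 4-O-prenyl ether of 1; 4 ortho-dienone; 5 C-(1,1-dimethylallyl) trihydroxybenzaldehyde; 6 its 4,6-bis-MOM ether; 7 benzyl ether of 6; 8 salicylaldehyde; 9 salicyl alcohol; 10 2-methoxy-4-vinylphenol; 11 o-quinone methide; 12 (2S)-flavan; 13 its 4′-O-Boc carbonate; 14 flavan-4-ol; 15 protected flavanone; 16 target.

## Analysis of the target

Compound 16 is a (2S)-flavanone: a chroman-4-one (aromatic ring A fused to the oxygen heterocycle, ring C) carrying a 4-hydroxy-3-methoxyphenyl group (ring B) at C2. Ring A is substituted everywhere except C8: O1 at C8a, the carbonyl-bearing C4a, hydroxyls at C5 and C7 and, between them at C6, a 2-methylbut-3-en-2-yl (1,1-dimethylallyl) group bonded through its quaternary carbon. C2 is the only stereocentre. It is benzylic, bonded to O1 and β to the C4 carbonyl, so it can be lost by ring opening to the 2′-hydroxychalcone under base and by ionisation of the C2–O1 bond, which the para hydroxyl of ring B assists. The terminal alkene excludes hydrogenolysis, and with a free hydroxyl on each side it can close to a dihydrobenzofuran under strong acid or long heating. The difficulties are therefore three: placing the dimethylallyl group on C6 and not C8, telling apart the three ring A oxygens (O1, O5, O7), and creating C2 as one enantiomer in a molecule that racemises once ketone and 4′-hydroxyl are both present. The strategy rests on ring C being the chain O1–C2–C3–C4 closed onto C8a and C4a: the atoms O1, C8a, C4a and C4 form the heterodiene of an o-quinone methide, and C2–C3 with ring B attached is the vinyl group of the commercial styrene 10. C4 is carried as CH2 through ring formation and oxidised afterwards, at the one benzylic position that three ring A oxygens activate.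

## Retrosynthetic reasoning

**16 ⇒ 15.** The last operation is deprotection only. The alkene forbids hydrogenolysis and the 4′-hydroxyflavanone forbids base, so O5 carries a benzyl ether, O7 a methoxymethyl acetal and O4′ a tert-butyl carbonate. All three fall to one Lewis acid in the presence of a cation scavenger.

**15 ⇒ 14 ⇒ 13.** The C4 carbonyl is traced back to a methylene group by way of the alcohol 14. The C4–H bonds are the ones to oxidise because C4 is benzylic to ring A and ortho or para to O1, O5 and O7, whereas the C2–H bond sits on ring B, which the carbonate makes electron-poor. The gain is that ring C can be formed without an enolisable ketone and by a cycloaddition.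

**13 ⇒ 12.** The carbonate is removed in the retrosynthetic sense because the free 4′-hydroxyl is needed in the ring-forming step, as the activating group of the styrene and as the point at which the catalyst holds it.

**12 ⇒ 9 + 10 (through 11).** The bonds O1–C2 and C3–C4 are cut. Both lie in ring C, so this one disconnection detaches ring B with C2 and C3 as the commercial styrene 10 and leaves ring A with C4 as the salicyl alcohol 9. No other pair of ring C bonds gives two fragments of such unequal complexity with the stereocentre formed in the same event. The forward reaction has to dehydrate 9 to the methide 11 and add 10 across O1 and C4 with the aryl group at C2 and with control of the face at C2.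

**9 ⇒ 8 ⇒ 7 ⇒ 6.** The hydroxymethyl group comes from a formyl group by hydride reduction. Ring A has two oxygens ortho to C4a, and whichever is free becomes O1; this decides between a C6- and a C8-substituted chroman. The oxygen next to the dimethylallyl group (future O5) is therefore benzylated while the other two are acetals (7), and the acetal next to the formyl group is then removed by chelation to give 8.

**6 ⇒ 5 ⇒ 3 ⇒ 1 + 2.** The bond between the ring and the quaternary carbon is cut by an aromatic Claisen retron, leading to a prenyl aryl ether. The ether is placed on the oxygen para to the formyl group (future O7) and not on a flanking oxygen. In 3 the two ortho carbons are equivalent and the para carbon is substituted, so the rearrangement has a single outcome and a second shift to a free para carbon cannot occur. The flanking-oxygen ether would leave that para carbon open, and on electron-rich rings of this kind the second shift competes strongly. The most awkward substituent is thus installed on a symmetric seven-carbon aromatic in two steps from 1 and 2.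

## Alternatives that were turned down

**Alternative 1:** Ring A is disconnected at C5–C6, C7–C8 and C4a–C5 and built last on an enantiopure dihydropyranone.
- Forward key step: irradiation of the diazoketone A2 causes Wolff rearrangement to a vinylketene. This adds to the siloxyalkyne A3 in a (2+2) reaction, and four-electron ring opening, six-electron ring closure and tautomerisation give the bis-silyl ether A1. Desilylation of A1 would give 16.
- For it: the connectivity fixes every ring A substituent. The dimethylallyl group arrives on the alkyne carbon between the two oxygens, O5 is free and O7 silylated without any protecting-group manoeuvre, and C4 is already a ketone. On regiocontrol of ring A and on the absence of a late oxidation it is stronger than the chosen route.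
- Against it: A2 is an enantiopure 2-aryl-2,3-dihydropyran-4-one with a diazoacetyl group and needs its own multi-step asymmetric synthesis. Its C2 is a benzylic β-alkoxy enone position that can ring-open under the irradiation and the heating needed to finish the cascade, so the stereocentre is at risk in the key step. A3 has a quaternary propargylic carbon, which slows the (2+2) step and lets ketene dimerisation compete, and A3 itself takes several steps from an ester.
- Comparison: the chosen route offers a far shorter approach (six steps to 9 from a commercial aldehyde) and creates C2 in the ring-forming step instead of carrying it through photolysis.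

**Alternative 2:** Ring C is cut at O1–C8a and C4–C4a, so ring A enters as an aryne.
- Forward key step: CsF releases the aryne from the silyl triflate A5. The alkoxide of the (S)-hydroxy ester A6 adds at C8a, remote from the flanking alkoxy group, and the aryl anion formed at C4a attacks the ester to give the flavanone A4.
- For it: C2 comes from a dependable asymmetric hydrogenation of a β-keto ester, two bonds and ring C form at once, C4 is a ketone from the start, and the aryne regiochemistry is predictable. On certainty of the C2 configuration it is stronger than the chosen route.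
- Against it: A4 has no substituent at C6. The dimethylallyl group would have to be added to the finished flavanone by unmasking O5, prenylation and a thermal shift. In that ether C8 is a free para carbon, so migration on to C8 competes, and the flavanone must survive base and high temperature, both of which open ring C and racemise C2. Aliphatic alkoxides add to arynes less cleanly than phenoxides, the β-alkoxide can eliminate to a cinnamate or undergo retro-aldol cleavage under fluoride, and A5 takes several steps.
- Comparison: the chosen route places the dimethylallyl group before any stereocentre exists, on a substrate where the shift can go only one way, and never exposes a flavanone to base or heat.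

**Alternative 3:** C4–C4a is cut as a Friedel–Crafts acylation and O1–C2 as an aryl ether made with inversion.
- Forward key step: Mitsunobu reaction of the (R)-hydroxy ester A10 with the symmetric phenol A9, followed by ester cleavage, gives the acid A8. Its mixed anhydride with (CF3CO)2O acylates the ring carbon ortho to the ether oxygen and closes ring C to A7.
- For it: every step is of a known type, the nucleophile is symmetric so the acylation has no regiochemical question, and C4 is a ketone from the outset. Up to A7 it is more reliable than the chosen route is up to 12.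
- Against it: displacement at a benzylic carbinol β to an ester competes with elimination to the cinnamate, and the 3-aryl-3-aryloxy acid can lose the phenol under strongly acidic acylation, which erodes C2. The decisive point is that A7 again lacks the dimethylallyl group. Two identical benzyl ethers must be told apart, the shift run with C8 free, and the second benzyl group removed without hydrogenation, all on a fragile flavanone and at a cost of five or more further steps.
- Comparison: the chosen route is shorter (eleven steps) and concentrates its risk in one ring-forming step on a robust flavan.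

Key step: step 7

## Route

Assumption: the sense of induction of a given catalyst antipode cannot be derived with confidence for a methide without a substituent at the methide carbon; the antipode that delivers the (2S)-flavan is identified from the first run, and the route is written for it.

**Step 1**
Reactants: 1 2,4,6-trihydroxybenzaldehyde; 2 3-methylbut-2-en-1-ol (prenol)
Product: 3 2,6-dihydroxy-4-[(3-methylbut-2-en-1-yl)oxy]benzaldehyde
Conditions: PPh3, diisopropyl azodicarboxylate, THF, 0 °C → rt
Reagents that add atoms: none
Why: Mitsunobu etherification; the 4-hydroxyl is the most acidic phenol (para to the formyl group) and the only one not held in a hydrogen bond to the carbonyl oxygen, so it should react first, and the neutral conditions avoid the C-alkylation that a phloroglucinol anion shows with allylic halides.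

**Step 2**
Reactants: 3 2,6-dihydroxy-4-[(3-methylbut-2-en-1-yl)oxy]benzaldehyde
Product: 5 2,4,6-trihydroxy-3-(2-methylbut-3-en-2-yl)benzaldehyde, via ortho-dienone 4 (not isolated)
Conditions: N,N-diethylaniline, 180 °C, sealed tube, Ar
Reagents that add atoms: none
Why: Aromatic Claisen rearrangement ([3,3] shift) delivers the allyl unit with transposition to a ring carbon ortho to the ether oxygen, giving the 1,1-dimethylallyl group; the two ortho carbons are equivalent and the para carbon bears the formyl group, so the dienone 4 can only enolise to 5 and no second shift to a free para carbon is possible.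

**Step 3**
Reactants: 5 2,4,6-trihydroxy-3-(2-methylbut-3-en-2-yl)benzaldehyde
Product: 6 2-hydroxy-4,6-bis(methoxymethoxy)-3-(2-methylbut-3-en-2-yl)benzaldehyde
Conditions: MOMCl (2.2 equiv), i-Pr2NEt, CH2Cl2, 0 °C → rt
Reagents that add atoms: chloromethyl methyl ether, COCCl
Why: O-alkylation to the acetals; the non-chelated 4-hydroxyl and then the unhindered 6-hydroxyl should react, while the 2-hydroxyl, hydrogen-bonded to the formyl oxygen and shielded by the neighbouring quaternary carbon, should stay free, in line with the usual bis-protection of 2,4,6-trihydroxyaryl carbonyl compounds.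

**Step 4**
Reactants: 6 2-hydroxy-4,6-bis(methoxymethoxy)-3-(2-methylbut-3-en-2-yl)benzaldehyde
Product: 7 2-(benzyloxy)-4,6-bis(methoxymethoxy)-3-(2-methylbut-3-en-2-yl)benzaldehyde
Conditions: BnBr, Cs2CO3, Bu4NI (cat.), DMF, 50 °C
Reagents that add atoms: benzyl bromide, BrCc1ccccc1
Why: Williamson etherification of the only remaining nucleophilic site; Cs2CO3 in DMF with iodide catalysis is chosen because this phenol is both chelated and flanked by a quaternary carbon.

**Step 5**
Reactants: 7 2-(benzyloxy)-4,6-bis(methoxymethoxy)-3-(2-methylbut-3-en-2-yl)benzaldehyde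
Product: 8 2-(benzyloxy)-6-hydroxy-4-(methoxymethoxy)-3-(2-methylbut-3-en-2-yl)benzaldehyde
Conditions: MgBr2·OEt2, Et2O–CH2Cl2, 0 °C → rt
Reagents that add atoms: none
Why: Chelation-controlled acetal cleavage; magnesium binds the formyl oxygen and the coplanar acetal oxygen at C6 and bromide opens the activated methoxymethyl group, whereas the acetal at C4 cannot chelate and an ortho benzyl ether needs much more forcing conditions with this reagent.

**Step 6**
Reactants: 8 2-(benzyloxy)-6-hydroxy-4-(methoxymethoxy)-3-(2-methylbut-3-en-2-yl)benzaldehyde
Product: 9 3-(benzyloxy)-2-(hydroxymethyl)-5-(methoxymethoxy)-4-(2-methylbut-3-en-2-yl)phenol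
Conditions: NaBH4, THF–MeOH, 0 °C; pH 7 buffer work-up
Reagents that add atoms: none
Why: Hydride reduction of the aldehyde; low temperature and a neutral work-up are used because this electron-rich salicyl alcohol ionises easily (self-condensation, or over-reduction through the methide), and 9 is taken on at once without chromatography on acidic silica.

**Step 7**
Reactants: 9 3-(benzyloxy)-2-(hydroxymethyl)-5-(methoxymethoxy)-4-(2-methylbut-3-en-2-yl)phenol; 10 2-methoxy-4-vinylphenol
Product: 12 4-[(2S)-5-(benzyloxy)-7-(methoxymethoxy)-6-(2-methylbut-3-en-2-yl)-3,4-dihydro-2H-chromen-2-yl]-2-methoxyphenol, via o-quinone methide 11 (not isolated)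
Conditions: 3,3′-bis(2,4,6-triisopropylphenyl)-1,1′-binaphthyl-2,2′-diyl hydrogen phosphate (10 mol %, enantiomer giving the (2S)-flavan), 4 Å molecular sieves, toluene, 0 °C → rt, slow addition of 9 to 10 (3 equiv)
Reagents that add atoms: none
Why: Proposed new method: the phosphoric acid protonates the benzylic hydroxyl of 9 and water leaves, giving the o-quinone methide 11, which is stabilised by the ether oxygens ortho and para to the methide carbon and stays hydrogen-bonded to the catalyst through its carbonyl oxygen while the phosphoryl oxygen binds the phenolic hydroxyl of 10. The electron-rich terminal carbon of the vinyl group (future C3) attacks the methide carbon (C4) and the methide oxygen (O1) closes on the benzylic carbon (C2) in an asynchronous inverse-demand hetero-Diels–Alder reaction that restores the aromaticity of ring A; in the stepwise limit the second bond is an oxa-1,6-addition of the ring A phenol to a p-quinone methide still held in the chiral ion pair. The closest known reaction type is the chiral phosphoric acid-catalysed (4+2) cycloaddition of o-quinone methides, made from o-hydroxybenzyl alcohols, with hydroxystyrenes, vinylindoles and enamides; new here is a methide without a substituent at the methide carbon combined with a para-hydroxystyrene, so that C2 is the only stereocentre formed. Ring C is closed as a six-membered dihydropyran by (4+2) cycloaddition, or by 6-exo-trig attack of O1 on C2 if the process is stepwise. The configuration at C2 is controlled by the catalyst alone, through two-point binding of the methide oxygen and the 4′-hydroxyl, which should expose one face of the benzylic carbon to O1. Regioselectivity (aryl at C2, not C3) follows from the polarity of both partners, and the single free phenol of ring A fixes which oxygen becomes O1, so that the dimethylallyl group ends at C6 and not C8. Chemoselectivity over attack of 11 on the free C8 position of 9 or 12 is sought by slow addition of 9 to an excess of 10.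

**Step 8**
Reactants: 12 4-[(2S)-5-(benzyloxy)-7-(methoxymethoxy)-6-(2-methylbut-3-en-2-yl)-3,4-dihydro-2H-chromen-2-yl]-2-methoxyphenol
Product: 13 tert-butyl 4-[(2S)-5-(benzyloxy)-7-(methoxymethoxy)-6-(2-methylbut-3-en-2-yl)-3,4-dihydro-2H-chromen-2-yl]-2-methoxyphenyl carbonate
Conditions: Boc2O, 4-(dimethylamino)pyridine (5 mol %), MeCN, rt
Reagents that add atoms: di-tert-butyl dicarbonate, CC(C)(C)OC(=O)OC(=O)OC(C)(C)C
Why: Acylation of the phenol under nucleophilic catalysis; the carbonate turns the para oxygen of ring B from a donor into an acceptor, which protects the phenol from the quinone of step 9 and deactivates the C2–H bond towards hydride abstraction.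

**Step 9**
Reactants: 13 tert-butyl 4-[(2S)-5-(benzyloxy)-7-(methoxymethoxy)-6-(2-methylbut-3-en-2-yl)-3,4-dihydro-2H-chromen-2-yl]-2-methoxyphenyl carbonate
Product: 14 tert-butyl 4-[(2S,4RS)-5-(benzyloxy)-4-hydroxy-7-(methoxymethoxy)-6-(2-methylbut-3-en-2-yl)-3,4-dihydro-2H-chromen-2-yl]-2-methoxyphenyl carbonate
Conditions: DDQ (2,3-dichloro-5,6-dicyano-1,4-benzoquinone, 1.2 equiv), CH2Cl2–H2O (10:1), 0 °C → rt
Reagents that add atoms: water, O
Why: Benzylic C–H oxidation by hydride abstraction with a quinone, the usual way to functionalise C4 of 5,7-dialkoxyflavans; the C4 cation is stabilised by O1, O5 and O7 and is captured by water, whereas C2–H sits on the deactivated ring B. The configuration at C4 is irrelevant because step 10 removes it.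

**Step 10**
Reactants: 14 tert-butyl 4-[(2S,4RS)-5-(benzyloxy)-4-hydroxy-7-(methoxymethoxy)-6-(2-methylbut-3-en-2-yl)-3,4-dihydro-2H-chromen-2-yl]-2-methoxyphenyl carbonate
Product: 15 tert-butyl 4-[(2S)-5-(benzyloxy)-7-(methoxymethoxy)-6-(2-methylbut-3-en-2-yl)-4-oxo-3,4-dihydro-2H-chromen-2-yl]-2-methoxyphenyl carbonate
Conditions: Dess–Martin periodinane, CH2Cl2, 0 °C → rt
Reagents that add atoms: none
Why: Dess–Martin oxidation of the secondary benzylic alcohol to the ketone under neutral conditions, which leave the acetal, the carbonate and the alkene untouched and give no base-induced ring opening at C2.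

**Step 11**
Reactants: 15 tert-butyl 4-[(2S)-5-(benzyloxy)-7-(methoxymethoxy)-6-(2-methylbut-3-en-2-yl)-4-oxo-3,4-dihydro-2H-chromen-2-yl]-2-methoxyphenyl carbonate
Product: 16 (2S)-5,7-dihydroxy-2-(4-hydroxy-3-methoxyphenyl)-6-(2-methylbut-3-en-2-yl)-2,3-dihydro-4H-chromen-4-one
Conditions: BCl3, C6HMe5, CH2Cl2, −78 → 0 °C; then MeOH, rt
Reagents that add atoms: none
Why: Lewis-acid deprotection with a cation scavenger; BCl3 cleaves the benzyl ether chelated to the C4 carbonyl, the methoxymethyl acetal and the tert-butyl carbonate, and pentamethylbenzene takes up the benzyl cation so that it does not alkylate C8 or the alkene. Neither hydrogenation (the vinyl group) nor base (C2 of a 4′-hydroxyflavanone) is involved.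

## Compound list

1 | 2,4,6-trihydroxybenzaldehyde | O=Cc1c(O)cc(O)cc1O | starting material
2 | 3-methylbut-2-en-1-ol (prenol) | CC(C)=CCO | starting material
3 | 2,6-dihydroxy-4-[(3-methylbut-2-en-1-yl)oxy]benzaldehyde | O=Cc1c(O)cc(OCC=C(C)C)cc1O | intermediate
4 | 2,6-dihydroxy-3-(2-methylbut-3-en-2-yl)-4-oxocyclohexa-1,5-diene-1-carbaldehyde (racemic ortho-dienone, not isolated) | O=CC1=C(O)C(C(C)(C)C=C)C(=O)C=C1O | intermediate
5 | 2,4,6-trihydroxy-3-(2-methylbut-3-en-2-yl)benzaldehyde | O=Cc1c(O)c(C(C)(C)C=C)c(O)cc1O | intermediate
6 | 2-hydroxy-4,6-bis(methoxymethoxy)-3-(2-methylbut-3-en-2-yl)benzaldehyde | O=Cc1c(O)c(C(C)(C)C=C)c(OCOC)cc1OCOC | intermediate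
7 | 2-(benzyloxy)-4,6-bis(methoxymethoxy)-3-(2-methylbut-3-en-2-yl)benzaldehyde | O=Cc1c(OCc2ccccc2)c(C(C)(C)C=C)c(OCOC)cc1OCOC | intermediate
8 | 2-(benzyloxy)-6-hydroxy-4-(methoxymethoxy)-3-(2-methylbut-3-en-2-yl)benzaldehyde | O=Cc1c(OCc2ccccc2)c(C(C)(C)C=C)c(OCOC)cc1O | intermediate
9 | 3-(benzyloxy)-2-(hydroxymethyl)-5-(methoxymethoxy)-4-(2-methylbut-3-en-2-yl)phenol | OCc1c(OCc2ccccc2)c(C(C)(C)C=C)c(OCOC)cc1O | intermediate
10 | 2-methoxy-4-vinylphenol | C=Cc1ccc(O)c(OC)c1 | starting material
11 | 5-(benzyloxy)-3-(methoxymethoxy)-6-methylidene-4-(2-methylbut-3-en-2-yl)cyclohexa-2,4-dien-1-one (o-quinone methide, not isolated) | C=C1C(=O)C=C(OCOC)C(C(C)(C)C=C)=C1OCc1ccccc1 | intermediate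
12 | 4-[(2S)-5-(benzyloxy)-7-(methoxymethoxy)-6-(2-methylbut-3-en-2-yl)-3,4-dihydro-2H-chromen-2-yl]-2-methoxyphenol | C=CC(C)(C)c1c(OCOC)cc2c(c1OCc1ccccc1)CC[C@@H](c1ccc(O)c(OC)c1)O2 | intermediate
13 | tert-butyl 4-[(2S)-5-(benzyloxy)-7-(methoxymethoxy)-6-(2-methylbut-3-en-2-yl)-3,4-dihydro-2H-chromen-2-yl]-2-methoxyphenyl carbonate | C=CC(C)(C)c1c(OCOC)cc2c(c1OCc1ccccc1)CC[C@@H](c1ccc(OC(=O)OC(C)(C)C)c(OC)c1)O2 | intermediate
14 | tert-butyl 4-[(2S,4RS)-5-(benzyloxy)-4-hydroxy-7-(methoxymethoxy)-6-(2-methylbut-3-en-2-yl)-3,4-dihydro-2H-chromen-2-yl]-2-methoxyphenyl carbonate (both C4 epimers) | C=CC(C)(C)c1c(OCOC)cc2c(c1OCc1ccccc1)C(O)C[C@@H](c1ccc(OC(=O)OC(C)(C)C)c(OC)c1)O2 | intermediate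
15 | tert-butyl 4-[(2S)-5-(benzyloxy)-7-(methoxymethoxy)-6-(2-methylbut-3-en-2-yl)-4-oxo-3,4-dihydro-2H-chromen-2-yl]-2-methoxyphenyl carbonate | C=CC(C)(C)c1c(OCOC)cc2c(c1OCc1ccccc1)C(=O)C[C@@H](c1ccc(OC(=O)OC(C)(C)C)c(OC)c1)O2 | intermediate
16 | (2S)-5,7-dihydroxy-2-(4-hydroxy-3-methoxyphenyl)-6-(2-methylbut-3-en-2-yl)-2,3-dihydro-4H-chromen-4-one | C=CC(C)(C)c1c(O)cc2c(c1O)C(=O)C[C@@H](c1ccc(O)c(OC)c1)O2 | target

## Step count and least certain steps

Total step count: 11. Longest linear sequence: 11 steps (from 1; 2 and 10 are commercial).

**Step 7 (key step, proposed new method).**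
- What may go wrong: low enantioselectivity if the bond to O1 forms in a loosely organised ion pair, or through a p-quinone methide that has left the catalyst. The selectivity may also erode afterwards by acid-induced reversible ionisation of the C2–O1 bond of 12, which the free para hydroxyl assists. Independently, 11 may be consumed by electrophilic attack on the free C8 position of 9 or 12 (oligomerisation), and 10 may oligomerise under acid.
- Fallback, using known chemistry: 9 and 10 are heated without catalyst (toluene, 110–130 °C, sealed tube, radical inhibitor). Thermal loss of water and the known (4+2) addition of o-quinone methides to styrenes should give racemic 4-[5-(benzyloxy)-7-(methoxymethoxy)-6-(2-methylbut-3-en-2-yl)-3,4-dihydro-2H-chromen-2-yl]-2-methoxyphenol F1. Preparative supercritical-fluid chromatography on a chiral stationary phase then separates it into 12 and the (2R)-enantiomer, 4-[(2R)-5-(benzyloxy)-7-(methoxymethoxy)-6-(2-methylbut-3-en-2-yl)-3,4-dihydro-2H-chromen-2-yl]-2-methoxyphenol F2, which is discarded. Stereocontrol moves from catalysis to separation, and the route resumes at 12.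

**Step 2.**
- What may go wrong: at the temperature of the shift, a liberated hydroxyl next to the new alkene (O4, or O2) may add to it to give a dihydrobenzofuran, the abnormal Claisen isomerisation may set in, or the polyphenolic aldehyde may decompose.
- Fallback: the hydroxyls are masked first, setting out from 1. MOMCl (2 equiv) and i-Pr2NEt give 2-hydroxy-4,6-bis(methoxymethoxy)benzaldehyde F3. Mitsunobu reaction of its chelated hydroxyl with 2 gives 2,4-bis(methoxymethoxy)-6-[(3-methylbut-2-en-1-yl)oxy]benzaldehyde F4. Claisen rearrangement of F4 in N,N-diethylaniline gives 6 directly, the liberated phenol being tied up in the hydrogen bond to the formyl group.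
- Why this is only the fallback: in F4 the para carbon is free, so a second shift to that carbon competes and the isomers would have to be separated.

**Step 5.**
- What may go wrong: insufficient discrimination, with loss of the C4 acetal (twisted by the neighbouring quaternary carbon and therefore more basic) or of the ortho benzyl ether.
- Fallback: from 7, both acetals are removed with dilute HCl in MeOH to give 2-(benzyloxy)-4,6-dihydroxy-3-(2-methylbut-3-en-2-yl)benzaldehyde F5. One equivalent of MOMCl with i-Pr2NEt then protects the non-chelated 4-hydroxyl selectively and returns to the route at 8.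

**Step 9.**
- What may go wrong: loss of H3 from the C4 cation to give the flav-3-ene, whose further oxidation to a flavylium ion destroys C2; or competing hydride abstraction at C2.
- Fallback: from 13, acetoxylation with Pb(OAc)4 in benzene, a known way to functionalise C4 of 5,7-dialkoxyflavans, should give tert-butyl 4-[(2S,4RS)-4-(acetyloxy)-5-(benzyloxy)-7-(methoxymethoxy)-6-(2-methylbut-3-en-2-yl)-3,4-dihydro-2H-chromen-2-yl]-2-methoxyphenyl carbonate F6. This ester cannot eliminate or be re-oxidised by a quinone. Solvolysis in aqueous acetone with pyridinium p-toluenesulfonate returns to the route at 14.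

**Step 11.**
- What may go wrong: acid-promoted addition of a liberated phenol (O5 or O7) to the vinyl group, C-benzylation despite the scavenger, cleavage of the 3′-methyl ether, or Lewis-acid ring opening with loss of configuration at C2.
- Fallback: staged unmasking from 15. MgBr2·OEt2 in toluene–Et2O removes only the benzyl group chelated to the carbonyl and gives tert-butyl 4-[(2S)-5-hydroxy-7-(methoxymethoxy)-6-(2-methylbut-3-en-2-yl)-4-oxo-3,4-dihydro-2H-chromen-2-yl]-2-methoxyphenyl carbonate F7. Dilute HCl in MeOH at rt then removes the acetal and the carbonate and returns to the route at 16.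

## Further compounds

F1 | step 7 | racemic 4-[5-(benzyloxy)-7-(methoxymethoxy)-6-(2-methylbut-3-en-2-yl)-3,4-dihydro-2H-chromen-2-yl]-2-methoxyphenol | C=CC(C)(C)c1c(OCOC)cc2c(c1OCc1ccccc1)CCC(c1ccc(O)c(OC)c1)O2
F2 | step 7 | 4-[(2R)-5-(benzyloxy)-7-(methoxymethoxy)-6-(2-methylbut-3-en-2-yl)-3,4-dihydro-2H-chromen-2-yl]-2-methoxyphenol | C=CC(C)(C)c1c(OCOC)cc2c(c1OCc1ccccc1)CC[C@H](c1ccc(O)c(OC)c1)O2
F3 | step 2 | 2-hydroxy-4,6-bis(methoxymethoxy)benzaldehyde | O=Cc1c(O)cc(OCOC)cc1OCOC
F4 | step 2 | 2,4-bis(methoxymethoxy)-6-[(3-methylbut-2-en-1-yl)oxy]benzaldehyde | O=Cc1c(OCC=C(C)C)cc(OCOC)cc1OCOC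
F5 | step 5 | 2-(benzyloxy)-4,6-dihydroxy-3-(2-methylbut-3-en-2-yl)benzaldehyde | O=Cc1c(OCc2ccccc2)c(C(C)(C)C=C)c(O)cc1O
F6 | step 9 | tert-butyl 4-[(2S,4RS)-4-(acetyloxy)-5-(benzyloxy)-7-(methoxymethoxy)-6-(2-methylbut-3-en-2-yl)-3,4-dihydro-2H-chromen-2-yl]-2-methoxyphenyl carbonate | C=CC(C)(C)c1c(OCOC)cc2c(c1OCc1ccccc1)C(OC(C)=O)C[C@@H](c1ccc(OC(=O)OC(C)(C)C)c(OC)c1)O2
F7 | step 11 | tert-butyl 4-[(2S)-5-hydroxy-7-(methoxymethoxy)-6-(2-methylbut-3-en-2-yl)-4-oxo-3,4-dihydro-2H-chromen-2-yl]-2-methoxyphenyl carbonate | C=CC(C)(C)c1c(OCOC)cc2c(c1O)C(=O)C[C@@H](c1ccc(OC(=O)OC(C)(C)C)c(OC)c1)O2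
A1 | alternative 1 | (2S)-5-hydroxy-2-{3-methoxy-4-[(triisopropylsilyl)oxy]phenyl}-6-(2-methylbut-3-en-2-yl)-7-[(triisopropylsilyl)oxy]-2,3-dihydro-4H-chromen-4-one | C=CC(C)(C)c1c(O[Si](C(C)C)(C(C)C)C(C)C)cc2c(c1O)C(=O)C[C@@H](c1ccc(O[Si](C(C)C)(C(C)C)C(C)C)c(OC)c1)O2
A2 | alternative 1 | (2S)-6-(diazoacetyl)-2-{3-methoxy-4-[(triisopropylsilyl)oxy]phenyl}-2,3-dihydro-4H-pyran-4-one | [N-]=[N+]=CC(=O)C1=CC(=O)C[C@@H](c2ccc(O[Si](C(C)C)(C(C)C)C(C)C)c(OC)c2)O1
A3 | alternative 1 | [(3,3-dimethylpent-4-en-1-yn-1-yl)oxy]triisopropylsilane | C=CC(C)(C)C#CO[Si](C(C)C)(C(C)C)C(C)C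
A4 | alternative 2 | (2S)-2-[3-methoxy-4-(methoxymethoxy)phenyl]-5,7-bis(methoxymethoxy)-2,3-dihydro-4H-chromen-4-one | COCOc1cc2c(c(OCOC)c1)C(=O)C[C@@H](c1ccc(OCOC)c(OC)c1)O2
A5 | alternative 2 | 3,5-bis(methoxymethoxy)-2-(trimethylsilyl)phenyl trifluoromethanesulfonate | COCOc1cc(OCOC)c([Si](C)(C)C)c(OS(=O)(=O)C(F)(F)F)c1
A6 | alternative 2 | methyl (3S)-3-hydroxy-3-[3-methoxy-4-(methoxymethoxy)phenyl]propanoate | COC(=O)C[C@H](O)c1ccc(OCOC)c(OC)c1
A7 | alternative 3 | 4-[(2S)-5,7-bis(benzyloxy)-4-oxo-3,4-dihydro-2H-chromen-2-yl]-2-methoxyphenyl acetate | O=C1C[C@@H](c2ccc(OC(C)=O)c(OC)c2)Oc2cc(OCc3ccccc3)cc(OCc3ccccc3)c12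
A8 | alternative 3 | (3S)-3-[4-(acetyloxy)-3-methoxyphenyl]-3-[3,5-bis(benzyloxy)phenoxy]propanoic acid | OC(=O)C[C@@H](c1ccc(OC(C)=O)c(OC)c1)Oc1cc(OCc2ccccc2)cc(OCc2ccccc2)c1
A9 | alternative 3 | 3,5-bis(benzyloxy)phenol | Oc1cc(OCc2ccccc2)cc(OCc2ccccc2)c1
A10 | alternative 3 | methyl (3R)-3-[4-(acetyloxy)-3-methoxyphenyl]-3-hydroxypropanoate | COC(=O)C[C@@H](O)c1ccc(OC(C)=O)c(OC)c1
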